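**Plan**
1. Retrosynthesis: the succinimide is opened by N→O acyl shift to a temporary 15,12-γ-lactone bearing the C16 acid; C11–C12 is then cut through the retron O–C12–C11–C9(H)–C8=C17 (a 4-penten-1-ol), giving the ring-B 8(17),9(11)-diene 11 and the C12–C16 aldehyde 14.
2. Diene 11 comes from sclareolide: C2 chlorination, lactone opening and dehydration, C7 oxygenation (7α-OH, then via the enone to 7β-OAc), and excision of C12 by decarboxylative desaturation. Aldehyde 14 comes in one operation from methyl 4-oxobutanoate.
3. Forward: a nickel-catalysed homoallylation joins 11 and 14 at C11–C12, returns hydride to C9, keeps the C8 methylene, and the C12 alkoxide closes the lactone. Desilylation, oxidation to the acid, amidation and lactone-to-imide acyl transfer finish the route.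
4. Stereochemistry: C5/C10 from sclareolide; C2 by equatorial C–H chlorination; C7 by axial hydride attack on the 7-ketone; C9 by α-face Ni–H delivery (β face blocked by the axial C10 methyl); C12 by the 1,3-anti oxanickelacycle; C13 by organocatalytic hydroxymethylation, held in the trans-lactone.
5. Enabling feature: ring B carries the exocyclic C8=C17 methylene next to C9–H, and the C12 carbinol is bis-homoallylic to it through C11. Ring B can therefore be unfolded to an s-cis 2,3-dimethylene diene whose C11 terminus takes the aldehyde; C12–O is γ to the C15 carbonyl, which allows the temporary lactone.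

Key step: step 11

Remark: labdane numbering is used (C15 and C16 are the imide carbonyls, C16 on C13); α/β refer to the decalin drawn with the C10 methyl β; the target SMILES corresponds to 2α-Cl, 7β-OAc, 12S, 13R.

**Step 1**
Reactants: 1 (+)-sclareolide
Product: 2 2α-chlorosclareolide
Conditions: Mn(TPP)Cl (cat.), TBACl (cat.), aq. NaOCl, CH2Cl2, rt
Reagents that add atoms: sodium hypochlorite, [Na+].[O-]Cl
Why: Manganese-porphyrin radical-rebound C–H chlorination should attack the most accessible, electron-rich methylene of sclareolide (C2, remote from the lactone) and deliver chlorine equatorially (2α).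

**Step 2**
Reactants: 2 2α-chlorosclareolide
Product: 4 allyl 2α-chloro-8α-hydroxy-13,14,15,16-tetranorlabdan-12-oate, via potassium hydroxy carboxylate 3 (not isolated)
Conditions: KOH, MeOH/H2O, 60 °C; evaporate; allyl bromide, DMF, rt
Reagents that add atoms: potassium hydroxide, [K+].[OH-]; allyl bromide, C=CCBr
Why: Saponification opens the lactone and SN2 O-alkylation of the carboxylate traps the open form before relactonisation; the equatorial C2 chloride has no antiperiplanar hydrogen and should survive, and no stereocenter is touched.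

**Step 3**
Reactants: 4 allyl hydroxy ester
Product: 5 allyl 2α-chloro-13,14,15,16-tetranorlabd-8(17)-en-12-oate
Conditions: SOCl2, pyridine, CH2Cl2, −78 °C
Reagents that add atoms: none
Why: Chlorosulfite formation and pyridine-mediated elimination at low temperature (SOCl2/pyridine dehydration of a tertiary alcohol) should favour loss of a methyl proton to give the exocyclic 8(17)-alkene.

**Step 4**
Reactants: 5 exocyclic alkene allyl ester
Product: 6 allyl 2α-chloro-7α-hydroxy-13,14,15,16-tetranorlabd-8(17)-en-12-oate
Conditions: SeO2 (cat.), t-BuOOH, CH2Cl2, rt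
Reagents that add atoms: tert-butyl hydroperoxide, CC(C)(C)OO (oxygen relayed through catalytic SeO2, O=[Se]=O)
Why: SeO2/t-BuOOH allylic oxidation (ene reaction then [2,3]-shift) should functionalise the ring methylene C7 rather than the hindered C9–H and deliver oxygen axially from the α face.

**Step 5**
Reactants: 6 7α-alcohol
Product: 7 allyl 2α-chloro-7-oxo-13,14,15,16-tetranorlabd-8(17)-en-12-oate
Conditions: Dess–Martin periodinane, CH2Cl2, 0 °C→rt
Reagents that add atoms: none
Why: Dess–Martin oxidation of the allylic alcohol under near-neutral conditions should give the exocyclic enone without migration of the double bond.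

**Step 6**
Reactants: 7 enone
Product: 8 allyl 2α-chloro-7β-hydroxy-13,14,15,16-tetranorlabd-8(17)-en-12-oate
Conditions: NaBH4, CeCl3·7H2O, MeOH, −78 °C
Reagents that add atoms: none
Why: Luche 1,2-reduction; the small hydride should attack C7 axially from the α face and so give the equatorial 7β-alcohol, while the esters are untouched.

**Step 7**
Reactants: 8 7β-alcohol
Product: 9 allyl 7β-acetoxy-2α-chloro-13,14,15,16-tetranorlabd-8(17)-en-12-oate
Conditions: Ac2O, pyridine, DMAP (cat.), CH2Cl2, rt
Reagents that add atoms: acetic anhydride, CC(=O)OC(C)=O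
Why: DMAP-catalysed acylation of the only free hydroxyl installs the acetate of the target with retention at C7.

**Step 8**
Reactants: 9 acetate allyl ester
Product: 10 7β-acetoxy-2α-chloro-13,14,15,16-tetranorlabd-8(17)-en-12-oic acid
Conditions: Pd(PPh3)4 (cat.), morpholine, THF, rt
Reagents that add atoms: none
Why: Tsuji–Trost deallylation: Pd(0) ionises the unsubstituted allyl ester and morpholine traps the π-allyl, while the hindered equatorial C7 acetate, whose C–O bond lies near the nodal plane of the C8=C17 π bond, should not ionise.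

**Step 9**
Reactants: 10 carboxylic acid
Product: 11 7β-acetoxy-2α-chloro-12,13,14,15,16-pentanorlabda-8(17),9(11)-diene
Conditions: 9-mesitylacridine (cat.), Co(dmgH)2(py)Cl (cat.), CH2Cl2/MeCN, 400 nm LED, rt
Reagents that add atoms: none
Why: Photocatalytic decarboxylative desaturation (acridine/cobaloxime dual catalysis): decarboxylation gives the primary C11 radical, which cobalt dehydrogenates with loss of its only β-hydrogen (C9–H) to form the 9(11)-methylene and hence the s-cis diene under neutral conditions.

**Step 10**
Reactants: 12 methyl 4-oxobutanoate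
Product: 14 methyl (S)-4-[(tert-butyldimethylsilyl)oxy]-3-formylbutanoate, via hydroxy aldehyde 13 (not isolated)
Conditions: (R)-α,α-diphenylprolinol TMS ether (cat.), aq. HCHO, pH 7 buffer, PhMe, rt; then TBSCl, imidazole, CH2Cl2, 0 °C
Reagents that add atoms: formaldehyde, C=O; tert-butyldimethylsilyl chloride, CC(C)(C)[Si](C)(C)Cl
Why: Enamine-catalysed α-hydroxymethylation: the diarylprolinol silyl ether shields one enamine face, so the (R)-catalyst should give the (S)-aldehyde (C13), which is silylated at once to suppress lactonisation, dehydration and racemisation.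

**Step 11**
Reactants: 11 diene; 14 aldehyde (2 equiv)
Product: 16 7β-acetoxy-2α-chloro-16-[(tert-butyldimethylsilyl)oxy]labd-8(17)-en-15,12-olide (12S,13S; trans γ-lactone), via hydroxy ester 15 (not isolated)
Conditions: Ni(acac)2 (10 mol %), Et2Zn, THF, rt; aq. NH4Cl; then PPTS (cat.), CH2Cl2, rt
Reagents that add atoms: none
Why: Ni(0), formed from Ni(acac)2 and Et2Zn, binds the s-cis 8(17),9(11)-diene and undergoes oxidative cyclisation with the zinc-activated aldehyde to an oxanickelacycle (C11–C12 bond, η3-allyl over C9–C8–C17); ethyl transfer from zinc, β-hydride elimination and C–H reductive elimination then return hydrogen to C9 and leave the C8=C17 methylene, which is the nickel-catalysed homoallylation of aldehydes with 1,3-dienes. The only ring closed is the temporary γ-lactone, by 5-exo-trig attack of the C12 zinc alkoxide on the methyl ester, completed with PPTS. C9 is set by the substrate: the axial C10 methyl blocks the β face, so nickel and the hydrogen it delivers come from the α face, giving the natural 9α-H; C12 is set by the 1,3-anti preference of the oxanickelacycle, in which the aldehyde substituent lies trans to the bulky C10 on C9; C13 is carried in from 14, whose two CH2 arms impose little facial bias of their own. The step needs regioselectivity for C11 over C17, which should follow because the C11 terminus adjoins the fully alkyl-substituted C9 whereas the other half of the diene is deactivated by the C7 acetoxy group. It also needs chemoselectivity against nickel insertion into the allylic C7–O bond, which rests on that bond being equatorial and poorly aligned with the π system; the alkyl chloride, ester and silyl ether should be inert at room temperature.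

**Step 12**
Reactants: 16 lactone silyl ether
Product: 17 7β-acetoxy-2α-chloro-16-hydroxylabd-8(17)-en-15,12-olide
Conditions: HF·pyridine, THF/pyridine, 0 °C→rt
Reagents that add atoms: none
Why: Fluoride-mediated cleavage of the primary TBS ether under buffered conditions should leave the acetate, lactone and exocyclic alkene untouched.

**Step 13**
Reactants: 17 lactone alcohol
Product: 18 7β-acetoxy-2α-chloro-15,12-olidolabd-8(17)-en-16-oic acid (12S,13R; trans-paraconic acid)
Conditions: TEMPO (cat.), PhI(OAc)2, MeCN/H2O, rt
Reagents that add atoms: water, O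
Why: Oxoammonium oxidation of the primary alcohol through the aldehyde hydrate to the acid spares the alkene and acetate; any epimerisation at the aldehyde stage can only favour the desired trans-lactone.

**Step 14**
Reactants: 18 lactone acid
Product: 21 haterumaimide N, via acyl imidazolide 19 (not isolated), via lactone carboxamide 20 (not isolated)
Conditions: CDI, THF, rt; NH3 (dioxane), 0 °C; then DBU, MeCN, rt; aq. NH4Cl
Reagents that add atoms: ammonia, N
Why: CDI activation and ammonolysis give the primary amide, whose base-mediated intramolecular N-acylation by the lactone carbonyl (O→N acyl transfer, imide formation) closes the succinimide and frees the C12 hydroxyl; deprotonation of the imide N–H pulls the equilibrium and no stereocenter is touched.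

**Compound list**
1 | (+)-sclareolide | C[C@@]12CC[C@H]3C(C)(C)CCC[C@]3(C)[C@H]1CC(=O)O2 | starting material
2 | 2α-chlorosclareolide | C[C@@]12CC[C@H]3C(C)(C)C[C@H](Cl)C[C@]3(C)[C@H]1CC(=O)O2 | intermediate
3 | potassium 2α-chloro-8α-hydroxy-13,14,15,16-tetranorlabdan-12-oate | C[C@@]1(O)CC[C@H]2C(C)(C)C[C@H](Cl)C[C@]2(C)[C@H]1CC(=O)[O-].[K+] | intermediate
4 | allyl 2α-chloro-8α-hydroxy-13,14,15,16-tetranorlabdan-12-oate | C[C@@]1(O)CC[C@H]2C(C)(C)C[C@H](Cl)C[C@]2(C)[C@H]1CC(=O)OCC=C | intermediate
5 | allyl 2α-chloro-13,14,15,16-tetranorlabd-8(17)-en-12-oate | C=C1CC[C@H]2C(C)(C)C[C@H](Cl)C[C@]2(C)[C@H]1CC(=O)OCC=C | intermediate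
6 | allyl 2α-chloro-7α-hydroxy-13,14,15,16-tetranorlabd-8(17)-en-12-oate | C=C1[C@H](O)C[C@H]2C(C)(C)C[C@H](Cl)C[C@]2(C)[C@H]1CC(=O)OCC=C | intermediate
7 | allyl 2α-chloro-7-oxo-13,14,15,16-tetranorlabd-8(17)-en-12-oate | C=C1C(=O)C[C@H]2C(C)(C)C[C@H](Cl)C[C@]2(C)[C@H]1CC(=O)OCC=C | intermediate
8 | allyl 2α-chloro-7β-hydroxy-13,14,15,16-tetranorlabd-8(17)-en-12-oate | C=C1[C@@H](O)C[C@H]2C(C)(C)C[C@H](Cl)C[C@]2(C)[C@H]1CC(=O)OCC=C | intermediate
9 | allyl 7β-acetoxy-2α-chloro-13,14,15,16-tetranorlabd-8(17)-en-12-oate | C=C1[C@@H](OC(C)=O)C[C@H]2C(C)(C)C[C@H](Cl)C[C@]2(C)[C@H]1CC(=O)OCC=C | intermediate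
10 | 7β-acetoxy-2α-chloro-13,14,15,16-tetranorlabd-8(17)-en-12-oic acid | C=C1[C@@H](OC(C)=O)C[C@H]2C(C)(C)C[C@H](Cl)C[C@]2(C)[C@H]1CC(=O)O | intermediate
11 | 7β-acetoxy-2α-chloro-12,13,14,15,16-pentanorlabda-8(17),9(11)-diene | C=C1[C@@H](OC(C)=O)C[C@H]2C(C)(C)C[C@H](Cl)C[C@]2(C)C1=C | intermediate
12 | methyl 4-oxobutanoate | COC(=O)CCC=O | starting material
13 | methyl (S)-3-formyl-4-hydroxybutanoate | O=C[C@H](CO)CC(=O)OC | intermediate
14 | methyl (S)-4-[(tert-butyldimethylsilyl)oxy]-3-formylbutanoate | O=C[C@H](CO[Si](C)(C)C(C)(C)C)CC(=O)OC | intermediate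
15 | methyl (12S,13S)-7β-acetoxy-2α-chloro-12-hydroxy-16-[(tert-butyldimethylsilyl)oxy]labd-8(17)-en-15-oate | C=C1[C@@H](OC(C)=O)C[C@H]2C(C)(C)C[C@H](Cl)C[C@]2(C)[C@H]1C[C@H](O)[C@H](CO[Si](C)(C)C(C)(C)C)CC(=O)OC | intermediate
16 | (12S,13S)-7β-acetoxy-2α-chloro-16-[(tert-butyldimethylsilyl)oxy]labd-8(17)-en-15,12-olide (trans γ-lactone) | C=C1[C@@H](OC(C)=O)C[C@H]2C(C)(C)C[C@H](Cl)C[C@]2(C)[C@H]1C[C@@H]1OC(=O)C[C@H]1CO[Si](C)(C)C(C)(C)C | intermediate
17 | (12S,13S)-7β-acetoxy-2α-chloro-16-hydroxylabd-8(17)-en-15,12-olide | C=C1[C@@H](OC(C)=O)C[C@H]2C(C)(C)C[C@H](Cl)C[C@]2(C)[C@H]1C[C@@H]1OC(=O)C[C@H]1CO | intermediate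
18 | (12S,13R)-7β-acetoxy-2α-chloro-15,12-olidolabd-8(17)-en-16-oic acid | C=C1[C@@H](OC(C)=O)C[C@H]2C(C)(C)C[C@H](Cl)C[C@]2(C)[C@H]1C[C@@H]1OC(=O)C[C@H]1C(=O)O | intermediate
19 | 16-acyl imidazolide of 18 | C=C1[C@@H](OC(C)=O)C[C@H]2C(C)(C)C[C@H](Cl)C[C@]2(C)[C@H]1C[C@@H]1OC(=O)C[C@H]1C(=O)n3ccnc3 | intermediate
20 | (12S,13R)-7β-acetoxy-2α-chloro-15,12-olidolabd-8(17)-en-16-amide | C=C1[C@@H](OC(C)=O)C[C@H]2C(C)(C)C[C@H](Cl)C[C@]2(C)[C@H]1C[C@@H]1OC(=O)C[C@H]1C(N)=O | intermediate
21 | haterumaimide N | C=C1[C@@H](OC(C)=O)C[C@H]2C(C)(C)C[C@H](Cl)C[C@]2(C)[C@H]1C[C@H](O)[C@H]1CC(=O)NC1=O | target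

**Step count and risks**
Total steps: 14. Longest linear sequence: 13 (steps 1–9 and 11–14); step 10 is the convergent branch.

Step 11 is the most likely to fail. The aldehyde may bond at C17 instead of C11, hydride may return to C17 and give the tetrasubstituted 8,9-alkene, Ni(0) may insert into the allylic C7–O bond, ethyl may transfer from zinc to the aldehyde, or facial selectivity at C12 may be poor. The fallback sets out from acid 10 and returns at lactone 16, bypassing the diene. Acid 10 is esterified (N-hydroxyphthalimide, DIC, DMAP) to the redox-active N-hydroxyphthalimide ester F1. F1 undergoes chromium(II)-mediated decarboxylative addition of Nozaki–Hiyama–Kishi type (CrCl2, TMSCl, THF) to aldehyde 14, giving hydroxy ester 15 after acidic work-up and then lactone 16 with PPTS. C9 is then inherited from sclareolide and the C8 methylene is never disturbed. C12 would be set only by the weak Felkin bias of 14, so the cis- and trans-lactones would have to be separated at 16.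

Step 9 is next. The primary C11 radical may be reduced before cobalt captures it, cobalt hydride may re-add to the product and isomerise the diene, or the diene may dimerise under irradiation. The fallback sets out from acid 10 and returns at diene 11. Acid 10 is converted (N-hydroxypyridine-2-thione, DCC, DMAP) to the Barton ester F2. Photolysis of F2 with diphenyl diselenide gives the C11 phenyl selenide F3 by decarboxylative selenation. Oxidation with H2O2 gives the selenoxide F4, which should undergo syn-elimination at room temperature with the only β-hydrogen (C9–H) to give 11.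

Step 14 is third. The bicyclic tetrahedral intermediate of the acyl transfer may form too slowly, C13 deprotonation may open the lactone by Stobbe-type elimination, C13 may epimerise, or the acetate may be lost under base. The fallback sets out from lactone acid 18 and returns at target 21. Acid 18 is methylated (TMSCHN2, PhMe/MeOH) to the methyl ester F5. Cold methanolic ammonia (0 °C) should open the more electrophilic lactone carbonyl to the hydroxy amide ester F6. F6 closes onto the C16 methyl ester through an unstrained monocyclic 5-exo-trig transition state and gives 21 directly. The residual risk there is competing ammonolysis of the C7 acetate, so the reaction would be stopped at partial conversion.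

**Further compounds**
F1 | step 11 | N-hydroxyphthalimide ester of acid 10 | C=C1[C@@H](OC(C)=O)C[C@H]2C(C)(C)C[C@H](Cl)C[C@]2(C)[C@H]1CC(=O)ON1C(=O)c2ccccc2C1=O
F2 | step 9 | Barton ester (N-acyloxypyridine-2-thione) of acid 10 | C=C1[C@@H](OC(C)=O)C[C@H]2C(C)(C)C[C@H](Cl)C[C@]2(C)[C@H]1CC(=O)On1ccccc1=S
F3 | step 9 | 7β-acetoxy-2α-chloro-11-(phenylselanyl)-12,13,14,15,16-pentanorlabd-8(17)-ene | C=C1[C@@H](OC(C)=O)C[C@H]2C(C)(C)C[C@H](Cl)C[C@]2(C)[C@H]1C[Se]c1ccccc1
F4 | step 9 | selenoxide of F3 | C=C1[C@@H](OC(C)=O)C[C@H]2C(C)(C)C[C@H](Cl)C[C@]2(C)[C@H]1C[Se](=O)c1ccccc1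
F5 | step 14 | methyl ester of lactone acid 18 | C=C1[C@@H](OC(C)=O)C[C@H]2C(C)(C)C[C@H](Cl)C[C@]2(C)[C@H]1C[C@@H]1OC(=O)C[C@H]1C(=O)OC
F6 | step 14 | methyl (12S,13R)-7β-acetoxy-15-amino-2α-chloro-12-hydroxy-15-oxolabd-8(17)-en-16-oate | C=C1[C@@H](OC(C)=O)C[C@H]2C(C)(C)C[C@H](Cl)C[C@]2(C)[C@H]1C[C@H](O)[C@H](C(=O)OC)CC(N)=O
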